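**Retrosynthetic overview**

1. Target 36 ← MnO2 oxidation, desilylation and acetylation of diol 33 ← DIBAL opening of a temporary cis-fused α-alkylidene γ-lactone 32. Its C=O carbon is the future CH2OAc carbon; the ring fixes the side chain cis to OH on the five-membered ring and the Z trisubstituted alkene. The triene comes from a Suzuki coupling (29 + 31).
2. Lactone ← Pd–H reductive enyne cyclisation of alkynoate 26 ← cyclopentenol 23 ← spiro[4.5]decanone 17 (Stille hydroxymethylation, Saegusa oxidation, OH-directed reduction).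
3. 17 ← acyclic enyne 15 in one gold(I)/NIS cascade. The cyclohexane closes by C–C bond formation between the ring CH that carries the hydroxypropyl chain and the ring carbon that carries the exocyclic alkylidene. In the same event the cyclopentane arises by semipinacol ring expansion of a cyclobutanol.
4. Enabling feature: the quaternary spiro carbon is flanked by the CH–OH carbon of the five-membered ring (a ketone next to a quaternary centre is a semipinacol retron) and by the C(CH3)–OH carbon of the six-membered ring. The two oxygens are 1,3 across the spiro atom and can be tied as a silylene. The exocyclic tetrasubstituted enal on the ring carbon next to the ring CH is the trace of a 2-butynyl alkyne.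
5. 15 ← geraniol (Sharpless epoxidation; geraniol C1–C6 become the six cyclohexane carbons, its 3-methyl the ring methyl) + iodide 4 + cyclobutanone 12. Ring order: cyclohexane and cyclopentane together (step 10), then the temporary lactone (step 18, opened in step 23).

Key step: step 10

Assumption (chemistry): [Cp*RuCl]4, (tributylstannyl)methanol, the Ohira–Bestmann reagent, bis(dimethylamino)dimethylsilane and 2-(dichloromethyl)pinacolborane are treated as purchasable reagents; enantiopure (S)-dehydrolinalool is not assumed purchasable and is made from geraniol.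

**Route**

Step 1
Reactants: 1 geraniol
Product: 2 (2S,3S)-2,3-epoxygeraniol
Conditions: Ti(OiPr)4 (5 mol%), L-(+)-diethyl tartrate (6 mol%), t-BuOOH, 4 Å MS, CH2Cl2, −20 °C
Reagents that add atoms: tert-butyl hydroperoxide CC(C)(C)OO
Why: Katsuki–Sharpless asymmetric epoxidation, in which the L-(+)-tartrate–titanium complex delivers oxygen to one enantioface of the allylic alcohol and so sets the C–O stereocentre at the methyl-bearing carbon that becomes the ring C(CH3)–OH.

Step 2
Reactants: 2 (2S,3S)-2,3-epoxygeraniol
Product: 3 (2S,3R)-3-(chloromethyl)-2-methyl-2-(4-methylpent-3-en-1-yl)oxirane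
Conditions: PPh3, CCl4, NaHCO3, reflux
Reagents that add atoms: carbon tetrachloride ClC(Cl)(Cl)Cl
Why: Appel chlorination converts the primary alcohol into the chloride under near-neutral conditions that leave the trisubstituted epoxide and both stereocentres untouched.

Step 3
Reactants: 3 epoxy chloride; 4 tert-butyl(3-iodopropoxy)dimethylsilane
Product: 6 (6S)-11-[(tert-butyldimethylsilyl)oxy]-2,6-dimethylundec-2-en-7-yn-6-ol, via dilithio (S)-dehydrolinalool 5 (not isolated)
Conditions: n-BuLi (3.3 equiv), THF, −40 → −20 °C; then DMPU, 4, −20 °C → rt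
Reagents that add atoms: n-butyllithium [Li]CCCC; 4 tert-butyl(3-iodopropoxy)dimethylsilane ICCCO[Si](C)(C)C(C)(C)C
Why: Base-induced eliminative opening of a 2,3-epoxy chloride (Yadav–Takano propargylic alcohol synthesis) breaks only the C–O bond at the epoxide CH, so the tertiary carbinol keeps its configuration, and the lithium acetylide formed with the third equivalent of base is alkylated in situ by the primary iodide (SN2).

Step 4
Reactants: 6 alkynol
Product: 7 (5S)-5-[5-((tert-butyldimethylsilyl)oxy)pent-1-yn-1-yl]-5-methyloxolan-2-ol (anomer mixture)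
Conditions: O3, CH2Cl2/MeOH, −78 °C (Sudan III end point); then Me2S, −78 °C → rt
Reagents that add atoms: ozone [O-][O+]=O
Why: Ozonolysis with reductive work-up cleaves the electron-rich trisubstituted alkene much faster than the internal alkyne, and the resulting γ-hydroxy aldehyde closes to the five-membered lactol.

Step 5
Reactants: 7 lactol
Product: 8 (5S)-10-[(tert-butyldimethylsilyl)oxy]-5-methyldeca-1,6-diyn-5-ol
Conditions: dimethyl (1-diazo-2-oxopropyl)phosphonate, K2CO3, MeOH, 0 °C → rt
Reagents that add atoms: dimethyl (1-diazo-2-oxopropyl)phosphonate COP(=O)(OC)C(=[N+]=[N-])C(C)=O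
Why: Seyferth–Gilbert homologation with the Ohira–Bestmann reagent acts on the open hydroxy-aldehyde form of the lactol under mild carbonate conditions and converts CHO into a terminal alkyne.

Step 6
Reactants: 8 terminal diyne alcohol
Product: 9 (6S)-11-[(tert-butyldimethylsilyl)oxy]-6-methylundeca-2,7-diyn-6-ol
Conditions: n-BuLi (2.1 equiv), THF, −78 °C; MeI, −78 → 0 °C
Reagents that add atoms: iodomethane CI
Why: Double deprotonation gives the alkoxide–acetylide dianion, and methyl iodide alkylates the far more nucleophilic acetylide carbon while the hindered tertiary lithium alkoxide is inert in THF at low temperature.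

Step 7
Reactants: 9 diyne alcohol
Product: 11 (6S,7Z)-11-[(tert-butyldimethylsilyl)oxy]-7-iodo-6-methylundec-7-en-2-yn-6-ol, via (Z)-alkenylstannane 10 (not isolated)
Conditions: [Cp*RuCl]4 (2.5 mol%), Bu3SnH (1.05 equiv), CH2Cl2, rt; then I2, 0 °C
Reagents that add atoms: tributyltin hydride CCCC[SnH](CCCC)CCCC; iodine II
Why: Ruthenium-catalysed trans-hydrostannation of a propargylic alcohol, directed by an O–H···Cl–Ru hydrogen bond, should put tin on the alkyne carbon next to the carbinol and hydrogen trans to it at the propargylic triple bond only, and iododestannation with retention gives the (Z)-alkenyl iodide whose geometry later fixes the ring CH centre.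

Step 8
Reactants: 11 (Z)-alkenyl iodide; 12 cyclobutanone
Product: 14 (6S,7Z)-11-[(tert-butyldimethylsilyl)oxy]-7-(1-hydroxycyclobutyl)-6-methylundec-7-en-2-yn-6-ol, via dilithio alkenyl alkoxide 13 (not isolated)
Conditions: t-BuLi (3.05 equiv), Et2O, −78 °C; then 12, −78 → −40 °C
Reagents that add atoms: tert-butyllithium [Li]C(C)(C)C; 12 cyclobutanone O=C1CCC1
Why: Iodine–lithium exchange proceeds with retention of alkene geometry on the pre-formed lithium alkoxide, and the alkenyllithium adds 1,2 to the strained, highly electrophilic cyclobutanone to give the 1-alkenylcyclobutanol.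

Step 9
Reactants: 14 diol
Product: 15 (8S,9Z)-9-{4-[(tert-butyldimethylsilyl)oxy]butylidene}-6,6,8-trimethyl-8-(pent-3-yn-1-yl)-5,7-dioxa-6-silaspiro[3.5]nonane
Conditions: Me2Si(NMe2)2 (1.5 equiv), toluene, 80 °C
Reagents that add atoms: bis(dimethylamino)dimethylsilane CN(C)[Si](C)(C)N(C)C
Why: Aminosilane silylation driven by loss of volatile dimethylamine closes the six-membered dialkoxysilane ring under neutral conditions, tying the two tertiary oxygens together without ionising the allylic carbinols.

Step 10
Reactants: 15 silylene-tethered enyne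
Product: 17 (5R,6S,10S)-10-{3-[(tert-butyldimethylsilyl)oxy]propyl}-6-hydroxy-9-[(E)-1-iodoethylidene]-6-methylspiro[4.5]decan-1-one, via N-silylsuccinimide spiroketone 16 (not isolated)
Conditions: (JohnPhos)Au(MeCN)SbF6 (5 mol%), NIS (1.1 equiv, slow addition), 4 Å MS, CH2Cl2, −30 °C, dark; then 0.5 M citric acid, THF, rt
Reagents that add atoms: N-iodosuccinimide O=C1CCC(=O)N1I
Why: Cationic gold(I) activates the 2-butynyl triple bond, the trisubstituted alkene attacks it anti to gold through its CH terminus (6-endo-trig for the alkene, exo-dig for the alkyne) and closes the cyclohexane, and the tertiary cation developing next to the silyloxy cyclobutane is quenched by a semipinacol 1,2-shift of a cyclobutane CH2, which expands the four-membered ring to the cyclopentanone and creates the spiro centre; NIS then iododeaurates the exocyclic alkenylgold with retention and its succinimide anion takes up the silyl cation. The closest known reaction types are the gold(I)-catalysed pinacol-terminated 1,6-enyne cyclisation, the gold-catalysed cyclisation/ring expansion of alkenylcycloalkanol enynes, and NIS trapping of alkenylgold intermediates. The spiro carbon and the ring CH are set by stereospecific anti addition across the (Z)-alkene (new C–C bond on one face, migrating CH2 on the other), so the silyloxypropyl chain ends up cis to the new carbonyl carbon; the configuration relative to the existing carbinol is fixed by the silylene ring, which holds the carbinol oxygen syn to the former cyclobutanol carbon and forces the methyl group onto the face that receives the migrating CH2. Anti addition across the alkyne places the methyl group cis and the iodine trans to the ring CH, which is the enal geometry of the target. The step needs gold to choose the alkyne over the alkene and NIS to iodinate the alkenylgold rather than the alkene: the alkene is flanked by two quaternary oxygen-bearing carbons, no proton is released so the alkenylgold waits for the slowly added NIS, ring expansion of the strained cyclobutane outruns any shift from the acyclic carbinol, and the tether also blocks 5-exo hydroalkoxylation of the alkyne.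

Step 11
Reactants: 17 spiroketone iodide
Product: 18 (5R,6S,10R)-10-{3-[(tert-butyldimethylsilyl)oxy]propyl}-6-hydroxy-9-[(E)-1-hydroxypropan-2-ylidene]-6-methylspiro[4.5]decan-1-one
Conditions: Bu3SnCH2OH (1.5 equiv), Pd(PPh3)4 (10 mol%), dioxane, 90 °C
Reagents that add atoms: (tributylstannyl)methanol CCCC[Sn](CCCC)(CCCC)CO
Why: Kosugi–Migita–Stille coupling of the alkenyl iodide with (tributylstannyl)methanol transfers the hydroxymethyl group with retention of alkene geometry under neutral conditions that spare the β-hydroxy ketone.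

Step 12
Reactants: 18 allylic alcohol ketone
Product: 19 bis-TBS ketone (primary allylic OH of 18 silylated)
Conditions: TBSCl, imidazole, DMF, 0 °C → rt
Reagents that add atoms: tert-butyldimethylsilyl chloride CC(C)(C)[Si](C)(C)Cl
Why: Standard silylation protects the primary allylic alcohol selectively over the hindered tertiary alcohol.

Step 13
Reactants: 19 bis-TBS ketone
Product: 20 trimethylsilyl enol ether of 19 with the tertiary alcohol as its TMS ether
Conditions: TMSOTf (2.5 equiv), Et3N (4 equiv), CH2Cl2, 0 °C
Reagents that add atoms: trimethylsilyl trifluoromethanesulfonate C[Si](C)(C)OS(=O)(=O)C(F)(F)F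
Why: Soft enolisation forms the only possible silyl enol ether (the other α-carbon is quaternary) and caps the tertiary alcohol without generating a free β-alkoxide that could trigger retro-aldol cleavage.

Step 14
Reactants: 20 bis-TMS enol ether
Product: 22 (5R,6S,10R)-10-{3-[(tert-butyldimethylsilyl)oxy]propyl}-9-[(E)-1-((tert-butyldimethylsilyl)oxy)propan-2-ylidene]-6-hydroxy-6-methylspiro[4.5]dec-2-en-1-one, via TMS-ether enone 21 (not isolated)
Conditions: Pd(OAc)2 (1.1 equiv), MeCN, rt; then 0.5 M citric acid, THF, rt
Reagents that add atoms: none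
Why: Saegusa–Ito oxidation of the silyl enol ether installs the ring double bond, and the mildly acidic work-up removes only the labile tertiary trimethylsilyl ether.

Step 15
Reactants: 22 hydroxy enone
Product: 23 (1R,5S,6S,10R)-10-{3-[(tert-butyldimethylsilyl)oxy]propyl}-9-[(E)-1-((tert-butyldimethylsilyl)oxy)propan-2-ylidene]-6-methylspiro[4.5]dec-2-ene-1,6-diol
Conditions: Me4NBH(OAc)3 (5 equiv), MeCN/AcOH (1:1), −30 → −10 °C
Reagents that add atoms: none
Why: Evans–Saksena hydroxyl-directed 1,2-reduction, in which the tertiary alcohol binds boron and delivers hydride intramolecularly to the carbonyl face on which it sits, so the new secondary OH lies on the face of the five-membered ring opposite to the tertiary carbinol carbon.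

Step 16
Reactants: 24 3,3-diethoxyprop-1-yne
Product: 25 4,4-diethoxybut-2-ynoic acid
Conditions: n-BuLi, THF, −78 °C; CO2; cold 1 M HCl to pH 3
Reagents that add atoms: carbon dioxide O=C=O
Why: Lithiation of the terminal alkyne and carboxylation gives the alkynoic acid, the acetal surviving a brief cold acidification.

Step 17
Reactants: 23 cyclopentenol diol; 25 4,4-diethoxybut-2-ynoic acid
Product: 26 4,4-diethoxybut-2-ynoate ester of the secondary allylic alcohol of 23
Conditions: DIC (1.5 equiv), DMAP (10 mol%), CH2Cl2, −20 → 0 °C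
Reagents that add atoms: 25 4,4-diethoxybut-2-ynoic acid CCOC(OCC)C#CC(=O)O
Why: Steglich (carbodiimide) esterification acylates the secondary allylic alcohol while the tertiary alcohol is too hindered to react, and a low DMAP loading at low temperature limits conjugate addition to the ynoate.

Step 18
Reactants: 26 alkynoate ester
Product: 27 cis-fused (Z)-α-(2,2-diethoxyethylidene) γ-lactone (lactone O on the carbinol carbon, α-carbon bonded to the adjacent ring CH, acetal carbon cis to C=O)
Conditions: Pd2(dba)3·CHCl3 (5 mol%), P(o-tol)3 (20 mol%), AcOH (2 equiv), Et3SiH (5 equiv), toluene, rt → 40 °C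
Reagents that add atoms: none
Why: Palladium hydride-initiated reductive 1,6-enyne cyclisation (Trost type): syn hydropalladation of the ynoate with Pd α to the ester, 5-exo insertion of the ring alkene on the face carrying the ester oxygen (only the cis-fused bicycle can form, which sets the new ring CH cis to the carbinol oxygen) and silane reduction of the alkylpalladium, the syn H–Pd addition placing the vinylic H cis to the ring carbon and the acetal carbon cis to the lactone carbonyl.

Step 19
Reactants: 27 lactone acetal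
Product: 28 cis-fused (Z)-α-(2-oxoethylidene) γ-lactone
Conditions: PPTS (0.3 equiv), acetone/H2O (9:1), 45 °C; used at once
Reagents that add atoms: water O
Why: Mild acid-catalysed acetal hydrolysis frees the aldehyde without cleaving the primary silyl ethers.

Step 20
Reactants: 28 lactone enal
Product: 29 (E)-dienyl pinacol boronate of the lactone
Conditions: CrCl2 (8 equiv), Cl2CHBpin (2 equiv), LiI (4 equiv), THF, rt
Reagents that add atoms: 2-(dichloromethyl)-4,4,5,5-tetramethyl-1,3,2-dioxaborolane ClC(Cl)B1OC(C)(C)C(C)(C)O1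
Why: Takai–Utimoto borylative olefination, in which the gem-dichromium reagent adds to the aldehyde and eliminates to the (E)-alkenylboronate under non-basic conditions that tolerate the lactone, silyl ethers and free tertiary OH.

Step 21
Reactants: 30 6-methylhept-5-en-2-one
Product: 31 6-methylhepta-1,5-dien-2-yl trifluoromethanesulfonate
Conditions: LDA, THF, −78 °C; PhNTf2, −78 → 0 °C
Reagents that add atoms: N-phenylbis(trifluoromethanesulfonimide) O=S(=O)(N(c1ccccc1)S(=O)(=O)C(F)(F)F)C(F)(F)F
Why: Kinetic deprotonation of the methyl ketone at the methyl group and O-triflation gives the 1,1-disubstituted enol triflate.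

Step 22
Reactants: 29 (E)-dienylboronate; 31 enol triflate
Product: 32 trienyl lactone (complete C30 skeleton)
Conditions: Pd(PPh3)4 (5 mol%), aq. K3PO4, THF, 40 °C
Reagents that add atoms: 31 6-methylhepta-1,5-dien-2-yl trifluoromethanesulfonate C=C(OS(=O)(=O)C(F)(F)F)CCC=C(C)C
Why: Suzuki–Miyaura coupling joins the alkenylboronate and the enol triflate with retention at both sp2 carbons and completes the cross-conjugated triene.

Step 23
Reactants: 32 trienyl lactone
Product: 33 diol (primary allylic CH2OH and ring CH–OH, cis)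
Conditions: DIBAL-H (5 equiv), CH2Cl2, −78 → −20 °C; Rochelle salt
Reagents that add atoms: none
Why: DIBAL-H reduces the α-alkylidene lactone in a 1,2 sense through the lactol to the diol, which opens the temporary ring without touching the alkenes or silyl ethers.

Step 24
Reactants: 33 diol
Product: 34 primary allylic acetate
Conditions: Ac2O (1.1 equiv), 2,4,6-collidine, CH2Cl2, −20 °C
Reagents that add atoms: acetic anhydride CC(=O)OC(C)=O
Why: Acetylation with one equivalent of anhydride at low temperature discriminates the primary allylic alcohol from the neopentyl-type secondary and the tertiary alcohols.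

Step 25
Reactants: 34 allylic acetate
Product: 35 tetraol monoacetate (both TBS ethers removed)
Conditions: HF·pyridine, pyridine, THF, 0 °C → rt
Reagents that add atoms: none
Why: Buffered HF·pyridine removes both primary silyl ethers while the allylic acetate, the triene and the free alcohols are stable.

Step 26
Reactants: 35 tetraol monoacetate
Product: 36 target CNP0204268.1
Conditions: activated MnO2 (20 equiv), CH2Cl2, rt
Reagents that add atoms: none
Why: Manganese dioxide oxidises only the allylic primary alcohol to the tetrasubstituted enal with retention of geometry, leaving the saturated primary, the non-allylic secondary and the tertiary alcohols untouched.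

**Compound list**

1 | geraniol, (2E)-3,7-dimethylocta-2,6-dien-1-ol | CC(C)=CCC/C(C)=C/CO | starting material
2 | (2S,3S)-2,3-epoxygeraniol | CC(C)=CCC[C@]1(C)O[C@H]1CO | intermediate
3 | (2S,3R)-3-(chloromethyl)-2-methyl-2-(4-methylpent-3-en-1-yl)oxirane (chloride of 2, same spatial arrangement) | CC(C)=CCC[C@]1(C)O[C@H]1CCl | intermediate
4 | tert-butyl(3-iodopropoxy)dimethylsilane | ICCCO[Si](C)(C)C(C)(C)C | starting material
5 | dilithio (S)-dehydrolinalool (lithium alkoxide and lithium acetylide of (S)-3,7-dimethyloct-6-en-1-yn-3-ol) | [Li]C#C[C@@](C)(O[Li])CCC=C(C)C | intermediate (not isolated)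
6 | (6S)-11-[(tert-butyldimethylsilyl)oxy]-2,6-dimethylundec-2-en-7-yn-6-ol | CC(C)(C)[Si](C)(C)OCCCC#C[C@@](C)(O)CCC=C(C)C | intermediate
7 | (5S)-5-[5-((tert-butyldimethylsilyl)oxy)pent-1-yn-1-yl]-5-methyloxolan-2-ol, anomer mixture | CC(C)(C)[Si](C)(C)OCCCC#C[C@@]1(C)OC(O)CC1 | intermediate
8 | (5S)-10-[(tert-butyldimethylsilyl)oxy]-5-methyldeca-1,6-diyn-5-ol | CC(C)(C)[Si](C)(C)OCCCC#C[C@@](C)(O)CCC#C | intermediate
9 | (6S)-11-[(tert-butyldimethylsilyl)oxy]-6-methylundeca-2,7-diyn-6-ol | CC(C)(C)[Si](C)(C)OCCCC#C[C@@](C)(O)CCC#CC | intermediate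
10 | (6S,7Z)-11-[(tert-butyldimethylsilyl)oxy]-6-methyl-7-(tributylstannyl)undec-7-en-2-yn-6-ol | CC#CCC[C@](C)(O)/C(=C/CCCO[Si](C)(C)C(C)(C)C)[Sn](CCCC)(CCCC)CCCC | intermediate (not isolated)
11 | (6S,7Z)-11-[(tert-butyldimethylsilyl)oxy]-7-iodo-6-methylundec-7-en-2-yn-6-ol | CC#CCC[C@](C)(O)/C(I)=C/CCCO[Si](C)(C)C(C)(C)C | intermediate
12 | cyclobutanone | O=C1CCC1 | starting material
13 | dilithio derivative of 11 (lithium alkoxide, 7-lithio alkene, geometry retained) | CC#CCC[C@](C)(O[Li])/C([Li])=C/CCCO[Si](C)(C)C(C)(C)C | intermediate (not isolated)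
14 | (6S,7Z)-11-[(tert-butyldimethylsilyl)oxy]-7-(1-hydroxycyclobutyl)-6-methylundec-7-en-2-yn-6-ol | CC#CCC[C@](C)(O)/C(=C/CCCO[Si](C)(C)C(C)(C)C)C1(O)CCC1 | intermediate
15 | (8S,9Z)-9-{4-[(tert-butyldimethylsilyl)oxy]butylidene}-6,6,8-trimethyl-8-(pent-3-yn-1-yl)-5,7-dioxa-6-silaspiro[3.5]nonane | CC#CCC[C@]1(C)O[Si](C)(C)OC2(CCC2)/C1=C\CCCO[Si](C)(C)C(C)(C)C | intermediate
16 | spiroketone 17 carrying a dimethyl(succinimido)silyl group on the tertiary oxygen | C1CC[C@]2([C@H](CCCO[Si](C)(C)C(C)(C)C)/C(=C(\C)I)CC[C@]2(C)O[Si](C)(C)N3C(=O)CCC3=O)C1=O | intermediate (not isolated)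
17 | (5R,6S,10S)-10-{3-[(tert-butyldimethylsilyl)oxy]propyl}-6-hydroxy-9-[(E)-1-iodoethylidene]-6-methylspiro[4.5]decan-1-one (OH, carbonyl carbon and silyloxypropyl chain on one face of the cyclohexane; methyl cis to ring CH on the alkene) | C1CC[C@]2([C@H](CCCO[Si](C)(C)C(C)(C)C)/C(=C(\C)I)CC[C@]2(C)O)C1=O | intermediate
18 | (5R,6S,10R)-10-{3-[(tert-butyldimethylsilyl)oxy]propyl}-6-hydroxy-9-[(E)-1-hydroxypropan-2-ylidene]-6-methylspiro[4.5]decan-1-one | C1CC[C@]2([C@H](CCCO[Si](C)(C)C(C)(C)C)/C(=C(\C)CO)CC[C@]2(C)O)C1=O | intermediate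
19 | TBS ether of 18 at the allylic primary alcohol (configuration as in 18) | C1CC[C@]2([C@H](CCCO[Si](C)(C)C(C)(C)C)/C(=C(\C)CO[Si](C)(C)C(C)(C)C)CC[C@]2(C)O)C1=O | intermediate
20 | trimethylsilyl enol ether of 19 with the tertiary alcohol as TMS ether (configuration as in 19) | C1(O[Si](C)(C)C)=CCC[C@]12[C@H](CCCO[Si](C)(C)C(C)(C)C)/C(=C(\C)CO[Si](C)(C)C(C)(C)C)CC[C@]2(C)O[Si](C)(C)C | intermediate
21 | spiro[4.5]dec-2-en-1-one 22 with the tertiary alcohol as TMS ether | C1=CC[C@]2([C@H](CCCO[Si](C)(C)C(C)(C)C)/C(=C(\C)CO[Si](C)(C)C(C)(C)C)CC[C@]2(C)O[Si](C)(C)C)C1=O | intermediate (not isolated)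
22 | (5R,6S,10R)-10-{3-[(tert-butyldimethylsilyl)oxy]propyl}-9-[(E)-1-((tert-butyldimethylsilyl)oxy)propan-2-ylidene]-6-hydroxy-6-methylspiro[4.5]dec-2-en-1-one | C1=CC[C@]2([C@H](CCCO[Si](C)(C)C(C)(C)C)/C(=C(\C)CO[Si](C)(C)C(C)(C)C)CC[C@]2(C)O)C1=O | intermediate
23 | (1R,5S,6S,10R)-10-{3-[(tert-butyldimethylsilyl)oxy]propyl}-9-[(E)-1-((tert-butyldimethylsilyl)oxy)propan-2-ylidene]-6-methylspiro[4.5]dec-2-ene-1,6-diol | C1=CC[C@]2([C@H](CCCO[Si](C)(C)C(C)(C)C)/C(=C(\C)CO[Si](C)(C)C(C)(C)C)CC[C@]2(C)O)[C@@H]1O | intermediate
24 | 3,3-diethoxyprop-1-yne | C#CC(OCC)OCC | starting material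
25 | 4,4-diethoxybut-2-ynoic acid | CCOC(OCC)C#CC(=O)O | intermediate
26 | 4,4-diethoxybut-2-ynoate of the C1 hydroxyl of 23 (configuration as in 23) | C1=CC[C@]2([C@H](CCCO[Si](C)(C)C(C)(C)C)/C(=C(\C)CO[Si](C)(C)C(C)(C)C)CC[C@]2(C)O)[C@@H]1OC(=O)C#CC(OCC)OCC | intermediate
27 | cis-fused γ-lactone on the cyclopentane with (Z)-α-(2,2-diethoxyethylidene) group; remaining centres as in 23 | CCOC(OCC)/C=C5/[C@@H]1CC[C@]2([C@H](CCCO[Si](C)(C)C(C)(C)C)/C(=C(\C)CO[Si](C)(C)C(C)(C)C)CC[C@]2(C)O)[C@@H]1OC5=O | intermediate
28 | cis-fused γ-lactone with (Z)-α-(2-oxoethylidene) group (aldehyde cis to lactone C=O) | O=C/C=C5/[C@@H]1CC[C@]2([C@H](CCCO[Si](C)(C)C(C)(C)C)/C(=C(\C)CO[Si](C)(C)C(C)(C)C)CC[C@]2(C)O)[C@@H]1OC5=O | intermediate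
29 | cis-fused γ-lactone with (Z)-α-[(E)-3-(pinacolboryl)prop-2-en-1-ylidene] group | CC6(C)OB(OC6(C)C)/C=C/C=C5/[C@@H]1CC[C@]2([C@H](CCCO[Si](C)(C)C(C)(C)C)/C(=C(\C)CO[Si](C)(C)C(C)(C)C)CC[C@]2(C)O)[C@@H]1OC5=O | intermediate
30 | 6-methylhept-5-en-2-one | CC(=O)CCC=C(C)C | starting material
31 | 6-methylhepta-1,5-dien-2-yl trifluoromethanesulfonate | C=C(OS(=O)(=O)C(F)(F)F)CCC=C(C)C | intermediate
32 | cis-fused γ-lactone carrying the complete (Z,E)-trienyl side chain | C=C(/C=C/C=C5/[C@@H]1CC[C@]2([C@H](CCCO[Si](C)(C)C(C)(C)C)/C(=C(\C)CO[Si](C)(C)C(C)(C)C)CC[C@]2(C)O)[C@@H]1OC5=O)CCC=C(C)C | intermediate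
33 | bis-TBS ether of the target skeleton with free CH2OH in place of CH2OAc and CH2OTBS in place of CHO | C=C(/C=C/C=C(\CO)[C@@H]1CC[C@]2([C@H](CCCO[Si](C)(C)C(C)(C)C)/C(=C(\C)CO[Si](C)(C)C(C)(C)C)CC[C@]2(C)O)[C@@H]1O)CCC=C(C)C | intermediate
34 | primary allylic acetate of 33 | C=C(/C=C/C=C(\COC(C)=O)[C@@H]1CC[C@]2([C@H](CCCO[Si](C)(C)C(C)(C)C)/C(=C(\C)CO[Si](C)(C)C(C)(C)C)CC[C@]2(C)O)[C@@H]1O)CCC=C(C)C | intermediate
35 | desilylated 34 (allylic CH2OH in place of the target CHO) | C=C(/C=C/C=C(\COC(C)=O)[C@@H]1CC[C@]2([C@H](CCCO)/C(=C(\C)CO)CC[C@]2(C)O)[C@@H]1O)CCC=C(C)C | intermediate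
36 | CNP0204268.1 | C=C(/C=C/C=C(\COC(C)=O)[C@@H]1CC[C@]2([C@H](CCCO)/C(=C(\C)C=O)CC[C@]2(C)O)[C@@H]1O)CCC=C(C)C | target

**Step count and risks**

Total step count: 26. Longest linear sequence: 24 steps (steps 1–15, 17–20 and 22–26; steps 16 and 21 make side fragments).

Steps most likely to fail:

1. Step 10. NIS may iodinate the alkene before gold has engaged the alkyne, which would give an iodonium-induced ring expansion without ring closure; alternatively the alkenyl–gold bond may be protonated before iodine arrives. The fallback separates the two events with stoichiometric gold. It sets out from 15, which is treated with Ph3PAuCl/AgOTf (1.05 equiv each) and 2,6-di-tert-butyl-4-methylpyridine in CH2Cl2 at −40 °C with no halogen source present. As no proton is released, the cascade should stop at the persistent alkenylgold(I) phosphine complex F1, with the silyl group held as its triflate. Only when 15 is consumed is NIS added (iododeauration with retention), and the same citric acid work-up returns the route at 17.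

2. Step 18. β-Hydride elimination of the alkylpalladium intermediate may outrun its reduction by the silane, giving cycloisomerisation to a diene; or the s-trans ester conformer may prevent ring closure so that the alkynoate is simply reduced. The fallback closes the ring by a radical and builds the alkene afterwards. It sets out from 23.
   - NBS and ethyl vinyl ether give the bromoacetal F2.
   - Bu3SnH/AIBN (Ueno–Stork 5-exo-trig cyclisation) gives the cis-fused bicyclic acetal F3.
   - Jones oxidation gives the saturated lactone F4.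
   - NaH/ethyl formate gives the chelated sodium enolate of the α-formyl lactone F5, which is trapped with PhNTf2 as the (Z)-enol triflate F6.
   - Palladium-catalysed formylation (CO, Bu3SnH, Pd(PPh3)4) with retention of geometry returns the route at 28.

3. Step 7. Tin hydride may add to the remote 2-butynyl triple bond (loss of site selectivity), or tin may be placed distal to the carbinol. The fallback reorders the sequence so that the hydrostannation meets a single alkyne. It sets out from 6.
   - The same ruthenium-catalysed trans-hydrostannation gives the stannane F7, and iodine gives the iodide F8.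
   - t-BuLi gives the dilithio species F9, which adds to cyclobutanone 12 to give the diol F10.
   - OsO4 (cat.)/NaIO4/2,6-lutidine cleaves only the unhindered trisubstituted alkene and gives the lactol F11.
   - The Ohira–Bestmann reagent gives the terminal alkyne F12.
   - n-BuLi (3 equiv) and MeI return the route at 14.

**Further compounds**

F1 | step 10 | alkenylgold(I) triphenylphosphine complex of the spiroketone with a dimethylsilyl triflate on the tertiary oxygen | C1CC[C@]2([C@H](CCCO[Si](C)(C)C(C)(C)C)/C(=C(\C)[Au-][P+](c3ccccc3)(c3ccccc3)c3ccccc3)CC[C@]2(C)O[Si](C)(C)OS(=O)(=O)C(F)(F)F)C1=O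
F2 | step 18 | 2-bromo-1-ethoxyethyl ether (bromoacetal) of the secondary alcohol of 23, acetal epimers | C1=CC[C@]2([C@H](CCCO[Si](C)(C)C(C)(C)C)/C(=C(\C)CO[Si](C)(C)C(C)(C)C)CC[C@]2(C)O)[C@@H]1OC(CBr)OCC
F3 | step 18 | cis-fused bicyclic ethyl acetal (2-ethoxy-tetrahydrofuran fused to the cyclopentane) | C5(OCC)C[C@@H]1CC[C@]2([C@H](CCCO[Si](C)(C)C(C)(C)C)/C(=C(\C)CO[Si](C)(C)C(C)(C)C)CC[C@]2(C)O)[C@@H]1O5
F4 | step 18 | cis-fused saturated γ-lactone | O=C5C[C@@H]1CC[C@]2([C@H](CCCO[Si](C)(C)C(C)(C)C)/C(=C(\C)CO[Si](C)(C)C(C)(C)C)CC[C@]2(C)O)[C@@H]1O5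
F5 | step 18 | sodium (Z)-enolate of the α-formyl lactone | [Na+].[O-]/C=C5/[C@@H]1CC[C@]2([C@H](CCCO[Si](C)(C)C(C)(C)C)/C(=C(\C)CO[Si](C)(C)C(C)(C)C)CC[C@]2(C)O)[C@@H]1OC5=O
F6 | step 18 | (Z)-enol triflate of the α-formyl lactone | FC(F)(F)S(=O)(=O)O/C=C5/[C@@H]1CC[C@]2([C@H](CCCO[Si](C)(C)C(C)(C)C)/C(=C(\C)CO[Si](C)(C)C(C)(C)C)CC[C@]2(C)O)[C@@H]1OC5=O
F7 | step 7 | (6S,7Z)-11-[(tert-butyldimethylsilyl)oxy]-2,6-dimethyl-7-(tributylstannyl)undeca-2,7-dien-6-ol | CC(C)=CCC[C@](C)(O)/C(=C/CCCO[Si](C)(C)C(C)(C)C)[Sn](CCCC)(CCCC)CCCC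
F8 | step 7 | (6S,7Z)-11-[(tert-butyldimethylsilyl)oxy]-7-iodo-2,6-dimethylundeca-2,7-dien-6-ol | CC(C)=CCC[C@](C)(O)/C(I)=C/CCCO[Si](C)(C)C(C)(C)C
F9 | step 7 | dilithio derivative of F8 (lithium alkoxide, 7-lithio alkene) | CC(C)=CCC[C@](C)(O[Li])/C([Li])=C/CCCO[Si](C)(C)C(C)(C)C
F10 | step 7 | (6S,7Z)-11-[(tert-butyldimethylsilyl)oxy]-7-(1-hydroxycyclobutyl)-2,6-dimethylundeca-2,7-dien-6-ol | CC(C)=CCC[C@](C)(O)/C(=C/CCCO[Si](C)(C)C(C)(C)C)C1(O)CCC1
F11 | step 7 | lactol from cleavage of F10 (5-methyl-oxolan-2-ol bearing the alkenylcyclobutanol at C5) | OC1CC[C@](C)(O1)/C(=C/CCCO[Si](C)(C)C(C)(C)C)C2(O)CCC2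
F12 | step 7 | terminal alkyne analogue of 14 | C#CCC[C@](C)(O)/C(=C/CCCO[Si](C)(C)C(C)(C)C)C1(O)CCC1
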